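Retrosynthesis: the phenol O–benzyl bond of a protected precursor is cut first, then the ester C1(=O)–O bond to the primary oxygen of tyrosol, then the C19–C20 bond in the middle of the acyl chain.
Enabling feature: the acyl part is an unbranched, saturated chain of forty carbons (C1 carbonyl to C40 methyl) with no heteroatom or stereocentre beyond C1, so C19 and C20 are plain CH2 groups and both can be primary alkyl radicals.
Forward: C19–C20 is made first by mixed Kolbe electrolysis of a C20 half ester with docosanoic acid; the methyl ester is hydrolysed, C1 is joined to the alcohol oxygen of O-benzyl tyrosol, and hydrogenolysis frees the phenol.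
No ring is formed: the only ring, the para-disubstituted benzene, arrives ready-made with tyrosol and is kept out of the electrolysis cell.
The target has no stereocentre and no double-bond geometry, so no stereochemistry has to be set.

Key step: step 3

Remark: the acyl chain is numbered from the ester carbonyl carbon (C1) to the terminal methyl (C40); the very long-chain intermediates are assumed to need warm solvents throughout, as is usual for waxes.

Step 1
Reactants: 1 eicosanedioic acid (HO2C(CH2)18CO2H)
Product: 2 dimethyl eicosanedioate
Conditions: MeOH, cat. H2SO4, reflux
Reagents that add atoms: methanol, CO
Why: Fischer esterification of both carboxyl groups should be driven to completion by the large excess of methanol, and the diester should crystallise on cooling.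

Step 2
Reactants: 2 dimethyl eicosanedioate
Product: 3 20-methoxy-20-oxoicosanoic acid (monomethyl eicosanedioate)
Conditions: Ba(OH)2 (0.5 equiv), MeOH with a little THF, 40 °C; filter the barium salt; then aq. HCl
Reagents that add atoms: barium hydroxide, [Ba+2].[OH-].[OH-]
Why: Half saponification of a symmetrical diester, in which the barium salt of the half ester should precipitate as it forms and so escape the second hydrolysis, unchanged diester staying in the filtrate and acidification of the salt releasing 3.

Step 3
Reactants: 3 20-methoxy-20-oxoicosanoic acid; 4 docosanoic acid (behenic acid, 3 equiv)
Product: 5 methyl tetracontanoate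
Conditions: NaOMe (0.05 equiv per acid), MeOH under a layer of light petroleum, 50 °C, undivided cell, smooth Pt anode, Pt cathode, constant current at high current density (about 0.2 A cm-2), run until faintly alkaline
Reagents that add atoms: none
Why: At the smooth Pt anode both carboxylates are oxidised by one electron and lose CO2, so that the 19-carbon radical MeO2C(CH2)17CH2• from 3 and the 21-carbon henicosyl radical from 4 arise side by side in the dense adsorbed layer and combine to the C19–C20 bond before they diffuse away. The closest known reaction type is the mixed (crossed) Kolbe electrolysis of a fatty acid with an alkanedioic acid half ester, the classical chain extension to very long-chain acids. No ring closes and no stereocentre is created, both carbons of the new bond being CH2 groups. The step needs cross-coupling over homo-coupling, which the threefold excess of the cheap acid 4 secures by letting nearly every radical from 3 meet a henicosyl partner, and it needs radical coupling over further oxidation to carbocations, which is secured by the unbranched primary carboxylates without α-substituent, the smooth Pt surface, the high current density and the low degree of neutralisation. The distal methyl ester is inert at the anode and cannot scramble in methanol, and the oxidisable phenol is not yet in the molecule. The three coupling products fall into different polarity classes (C42 alkane, C40 monoester 5, C38 diester), so 5 should be separable on silica with warm hexane/toluene despite the similar chain lengths.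

Step 4
Reactants: 5 methyl tetracontanoate
Product: 6 tetracontanoic acid
Conditions: KOH, 95% EtOH/toluene, reflux; then aq. HCl, hot toluene
Reagents that add atoms: potassium hydroxide, [K+].[OH-]
Why: Saponification of a methyl ester (BAc2 hydrolysis) is run hot in a toluene-containing medium because of the waxy substrate, and residual hydrocarbon can be washed from the potassium soap with hot hexane before acidification, with any trace of C38 diacid left behind on crystallisation.

Step 5
Reactants: 7 tyrosol (2-(4-hydroxyphenyl)ethanol)
Product: 8 2-[4-(benzyloxy)phenyl]ethanol
Conditions: BnBr (1.05 equiv), K2CO3, acetone, reflux
Reagents that add atoms: benzyl bromide, BrCc1ccccc1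
Why: Williamson ether synthesis in which K2CO3 deprotonates only the phenol (pKa about 10) and not the aliphatic alcohol (pKa about 16), so benzylation should go to the phenolic oxygen alone.

Step 6
Reactants: 6 tetracontanoic acid; 8 2-[4-(benzyloxy)phenyl]ethanol
Product: 10 2-[4-(benzyloxy)phenyl]ethyl tetracontanoate, via tetracontanoyl chloride 9 (not isolated)
Conditions: SOCl2, cat. DMF, toluene, 80 °C, then evaporation; 8, pyridine, cat. DMAP, toluene, 70 °C
Reagents that add atoms: none
Why: Acylation of a primary alcohol by an acid chloride under nucleophilic catalysis by DMAP, where the acid chloride is far more soluble than the acid, the benzyl ether masks the only other nucleophilic oxygen and hot toluene keeps the C40 chain in solution.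

Step 7
Reactants: 10 2-[4-(benzyloxy)phenyl]ethyl tetracontanoate
Product: 11 2-(4-hydroxyphenyl)ethyl tetracontanoate (target)
Conditions: H2 (1 atm), 10% Pd/C, THF/EtOAc, 50 °C; hot filtration
Reagents that add atoms: none
Why: Catalytic hydrogenolysis of the benzyl aryl ether should cleave only the O–CH2Ph bond, since the alkyl ester C–O bond is homobenzylic and not benzylic and the arene is not reduced under these mild neutral conditions.

Compound list
1 | eicosanedioic acid | OC(=O)CCCCCCCCCCCCCCCCCCC(=O)O | starting material
2 | dimethyl eicosanedioate | COC(=O)CCCCCCCCCCCCCCCCCCC(=O)OC | intermediate
3 | 20-methoxy-20-oxoicosanoic acid (monomethyl eicosanedioate) | COC(=O)CCCCCCCCCCCCCCCCCCC(=O)O | intermediate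
4 | docosanoic acid (behenic acid) | CCCCCCCCCCCCCCCCCCCCCC(=O)O | starting material
5 | methyl tetracontanoate | CCCCCCCCCCCCCCCCCCCCCCCCCCCCCCCCCCCCCCCC(=O)OC | intermediate
6 | tetracontanoic acid | CCCCCCCCCCCCCCCCCCCCCCCCCCCCCCCCCCCCCCCC(=O)O | intermediate
7 | tyrosol (2-(4-hydroxyphenyl)ethanol) | OCCc1ccc(O)cc1 | starting material
8 | 2-[4-(benzyloxy)phenyl]ethanol | OCCc1ccc(OCc2ccccc2)cc1 | intermediate
9 | tetracontanoyl chloride | CCCCCCCCCCCCCCCCCCCCCCCCCCCCCCCCCCCCCCCC(=O)Cl | intermediate
10 | 2-[4-(benzyloxy)phenyl]ethyl tetracontanoate | CCCCCCCCCCCCCCCCCCCCCCCCCCCCCCCCCCCCCCCC(=O)OCCc1ccc(OCc2ccccc2)cc1 | intermediate
11 | 2-(4-hydroxyphenyl)ethyl tetracontanoate | CCCCCCCCCCCCCCCCCCCCCCCCCCCCCCCCCCCCCCCC(=O)OCCc1ccc(O)cc1 | target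

Total step count: 7.
Longest linear sequence: 6 steps (steps 1, 2, 3, 4, 6 and 7, from diacid 1 to target 11); step 5 is a one-step side branch.

Steps most likely to fail

Step 3 (mixed Kolbe electrolysis): the waxy products may coat the anode and the sparingly soluble acids may starve the electrode. Current efficiency could then collapse, homo-coupling could take over, or the radicals could be oxidised further to cations. The fallback sets out from half ester 3 and comes back at ester 5. The free carboxyl group of 3 would be reduced chemoselectively with BH3·SMe2 in THF (0 °C to rt) to methyl 20-hydroxyicosanoate F1. An Appel reaction (CBr4, PPh3, CH2Cl2) would turn this into methyl 20-bromoicosanoate F2. Eicosylmagnesium bromide F3, made from commercial 1-bromoeicosane and Mg turnings in THF, would then be coupled with F2 under Li2CuCl4 catalysis (THF, −10 °C, Kochi-type alkyl–alkyl coupling). The copper-catalysed displacement of the primary bromide should outrun addition to the ester, giving methyl tetracontanoate 5 as the single coupling product. The chain would then be joined at C20–C21 by a polar instead of a radical union.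

Step 2 (half saponification): the second ester group may hydrolyse at a rate similar to the first if the barium salt does not precipitate cleanly from the THF-containing medium. That would leave a statistical mixture of diester, half ester and diacid that co-crystallises. The fallback sets out from diacid 1 and comes back at half ester 3 without passing through 2. Diacid 1 would be chemisorbed from warm THF on neutral Al2O3, to which a dicarboxylic acid binds through one carboxylate only. The free carboxyl end would be methylated with ethereal diazomethane and the half ester released with acetic acid in ether. The selectivity would then come from the surface and not from statistics, and no new compound arises (F0).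

Step 7 (hydrogenolysis): the wax ester may crystallise out of the warm solvent onto the Pd/C and stall the heterogeneous reaction, and forcing it may begin to saturate the phenol ring. The fallback sets out from acid 6 together with unprotected tyrosol 7 and comes back at target 11, leaving out steps 5 to 7. A Mitsunobu esterification (PPh3, DIAD, THF/toluene, 40 °C) should activate only the aliphatic hydroxyl as its alkoxyphosphonium salt. The carboxylate, by far the more acidic pronucleophile than the phenol, would displace it. This protecting-group-free, homogeneous route makes no new compound (F0).

Further compounds
F1 | step 3 | methyl 20-hydroxyicosanoate | COC(=O)CCCCCCCCCCCCCCCCCCCO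
F2 | step 3 | methyl 20-bromoicosanoate | COC(=O)CCCCCCCCCCCCCCCCCCCBr
F3 | step 3 | eicosylmagnesium bromide | CCCCCCCCCCCCCCCCCCCC[Mg]Br
F0 | step 2 | none | none
F0 | step 7 | none | none
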